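Ring B (C5–C10; labdane numbering, ring A = C1–C5, C10) is closed by an intramolecular Diels–Alder reaction. The structure supplies its own tether: the ester carbon on C4 and the hydroxyl oxygen on C6 are 1,3-related across C5, so the ring A acid is joined to a (1Z,3E)-dienol as a dienyl ester. Heating should form C5–C6 and C9–C10 in one operation, giving ring B, a temporary γ-lactone, the C10 quaternary centre and C9, all relayed from the single C4 stereocentre. Lactone opening returns the C4 methyl ester and the C6 oxygen; C5 is then inverted through the C6 ketone, and the side chain is attached by Negishi coupling before a final singlet-oxygen ene reaction.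

Key step: step 10

Numbering used throughout: decalin C1–C10; C17 = methyl on C8, C18 = carboxyl carbon on C4 (α), C19 = methyl on C4 (β), C20 = methyl on C10 (β); side chain C11–C16 from C9, with C16 the butenolide carbinol carbon. α is the face opposite the C10 methyl.

Assumption (step 2): the L-valine auxiliary with the HMPA/toluene protocol is taken to give the (R)-keto ester; should the opposite sense be found, D-valine tert-butyl ester or the THF protocol is used instead.
Assumption (step 20): the ProPhenol enantiomer is the one that delivers the (S)-carbinol, written here as (R,R).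

**Ring A acid**

Step 1
Reactants: 1 methyl 2-oxocyclohexane-1-carboxylate; 2 L-valine tert-butyl ester
Product: 3 tert-butyl (S)-2-{[2-(methoxycarbonyl)cyclohex-1-en-1-yl]amino}-3-methylbutanoate
Conditions: BF3·OEt2 (cat.), benzene, reflux, Dean–Stark
Reagents that add atoms: none
Why: Acid-catalysed condensation of the ketone with the primary amine should give the hydrogen-bonded, conjugated enamino ester (enamine formation); no new stereocentre is formed.

Step 2
Reactants: 3 chiral enamino ester
Product: 5 methyl (R)-1-methyl-2-oxocyclohexane-1-carboxylate, via α-methylated imino ester 4 (not isolated)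
Conditions: LiN(iPr)2, toluene, −78 °C; HMPA (1 equiv), MeI, −78 → −20 °C; then aq. citric acid, rt
Reagents that add atoms: methyl iodide, CI; water, O
Why: Asymmetric alkylation of a chiral lithio-enamino ester (Koga type): lithium is chelated by the valine ester so that the isopropyl group screens one face and MeI enters from the other, which sets the quaternary C4 centre, and hydrolysis of 4 then releases ketone and auxiliary.

Step 3
Reactants: 5 methyl (R)-1-methyl-2-oxocyclohexane-1-carboxylate
Product: 6 methyl (1R)-1,3-dimethyl-2-oxocyclohexane-1-carboxylate (both C3 epimers)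
Conditions: LiN(iPr)2, THF, −78 °C; MeI, −78 → 0 °C
Reagents that add atoms: methyl iodide, CI
Why: Enolate alkylation at the only enolisable (α′) position; the new methine centre is uncontrolled but is erased in step 4, and the quaternary centre cannot epimerise.

Step 4
Reactants: 6 methyl (1R)-1,3-dimethyl-2-oxocyclohexane-1-carboxylate
Product: 7 methyl (R)-1,3-dimethyl-2-{[(trifluoromethyl)sulfonyl]oxy}cyclohex-2-ene-1-carboxylate
Conditions: KN(SiMe3)2, THF, −78 °C; PhNTf2, −78 → 0 °C
Reagents that add atoms: N-phenylbis(trifluoromethanesulfonimide), O=S(=O)(N(c1ccccc1)S(=O)(=O)C(F)(F)F)C(F)(F)F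
Why: Enolisation is possible only toward the methyl-bearing carbon, so O-sulfonylation of the potassium enolate should give the tetrasubstituted enol triflate regiospecifically (enol triflate formation).

Step 5
Reactants: 7 enol triflate
Product: 8 methyl (R)-1,3-dimethylcyclohex-2-ene-1-carboxylate
Conditions: Pd(OAc)2 (5 mol %), PPh3, Bu3N, HCO2H, DMF, 60 °C
Reagents that add atoms: none
Why: Palladium-catalysed formate reduction of a vinyl triflate (oxidative addition, formate-to-hydride exchange with loss of CO2, reductive elimination) replaces OTf by H and leaves the double bond fixed at the future C5=C10.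

Step 6
Reactants: 8 methyl (R)-1,3-dimethylcyclohex-2-ene-1-carboxylate
Product: 9 (R)-1,3-dimethylcyclohex-2-ene-1-carboxylic acid
Conditions: KOH, MeOH–H2O, 80 °C; then aq. HCl to pH 2
Reagents that add atoms: potassium hydroxide, [K+].[OH-]
Why: Saponification of the hindered ester; the α-carbon is quaternary, so the stereocentre is safe under forcing base.

**Dienol component**

Step 7
Reactants: 10 3-(benzyloxy)propanal; 11 2-(triphenyl-λ5-phosphanylidene)propanal
Product: 12 (E)-5-(benzyloxy)-2-methylpent-2-enal
Conditions: toluene, 90 °C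
Reagents that add atoms: none
Why: Wittig olefination with a stabilised ylide, which should be E-selective and sets the future C8=C9 geometry.

Step 8
Reactants: 12 (E)-5-(benzyloxy)-2-methylpent-2-enal
Product: 13 (E)-{[(4-methylhex-3-en-5-yn-1-yl)oxy]methyl}benzene
Conditions: dimethyl (1-diazo-2-oxopropyl)phosphonate, K2CO3, MeOH, 0 °C → rt
Reagents that add atoms: dimethyl (1-diazo-2-oxopropyl)phosphonate, COP(=O)(OC)C(=[N+]=[N-])C(C)=O
Why: Seyferth–Gilbert homologation with the Ohira–Bestmann reagent converts the α-branched enal into the terminal enyne with retention of the alkene geometry.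

**Union, key step and ring B functionalisation**

Step 9
Reactants: 9 (R)-1,3-dimethylcyclohex-2-ene-1-carboxylic acid; 13 enyne
Product: 14 (1Z,3E)-6-(benzyloxy)-3-methylhexa-1,3-dien-1-yl (R)-1,3-dimethylcyclohex-2-ene-1-carboxylate
Conditions: Ru(η3-CH2C(CH3)CH2)2(Ph2P(CH2)4PPh2) (2 mol %), toluene, 65 °C
Reagents that add atoms: none
Why: Ruthenium-catalysed anti-Markovnikov addition of a carboxylic acid to a terminal alkyne through a ruthenium vinylidene, which is known to give Z enol esters and (Z)-dienyl esters from 2-substituted enynes; the E C8=C9 bond is untouched.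

Step 10
Reactants: 14 (1Z,3E)-dienyl ester
Product: 15 12-(benzyloxy)-13,14,15,16-tetranor-5β-labd-7-en-18,6α-olide (cis-fused decalin, 9β side chain, 10β methyl)
Conditions: 1,2-dichlorobenzene (0.01 M), BHT (cat.), argon, 210 °C, sealed tube
Reagents that add atoms: none
Why: Thermal, concerted but asynchronous [4+2] cycloaddition of the (1Z,3E)-1-acyloxydiene C6=C7–C8=C9 onto the unactivated trisubstituted ring A alkene C5=C10; the closest precedent is the type 1 intramolecular Diels–Alder reaction of 1,3,8-nonatrienes with a three-atom ester tether and a Z-diene. Ring B is closed by the cycloaddition itself (bonds C5–C6 and C9–C10), while the five-membered lactone (O–C18–C4–C5–C6) closes as the tether ring and is necessarily cis-fused to both carbocycles. Because the tether hangs from the C4 stereocentre, the diene can only reach the ring A face that carries C18, which fixes C10 (methyl β) and C5 relative to C4; suprafacial addition to the cyclic alkene makes the decalin cis (5β-H), a centre corrected in step 12. The Z enol-ester oxygen sits inside the diene, so only the transition state with ring A exo can span the tether; with the E C8=C9 geometry this places C11 cis to the C10 methyl (C9 as in the target) and the C6 oxygen α. The step needs regio- and facial selectivity, both enforced geometrically by the short tether against the weak electronic preference of the diene, and it needs forcing conditions because neither partner is activated. The quaternary C4 (reactive-rotamer effect) and the absence of a 1,5-hydrogen-shift pathway in this Z-dienyl ester should favour cyclisation over decomposition.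

Step 11
Reactants: 15 tricyclic lactone
Product: 17 methyl 12-(benzyloxy)-6α-hydroxy-13,14,15,16-tetranor-5β-labd-7-en-18-oate, via potassium hydroxy carboxylate 16 (not isolated)
Conditions: KOH (1.1 equiv), MeOH–H2O, 60 °C; evaporate; KHCO3, MeI, DMF, 0 °C → rt; crude product used at once
Reagents that add atoms: potassium hydroxide, [K+].[OH-]; methyl iodide, CI
Why: Saponification opens the γ-lactone and the carboxylate is O-methylated under essentially neutral conditions (SN2 on MeI), so the allylic alcohol is not alkylated and has little chance to relactonise before step 12; no stereocentre changes.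

Step 12
Reactants: 17 cis-fused hydroxy ester
Product: 19 methyl 12-(benzyloxy)-6-oxo-13,14,15,16-tetranorlabd-7-en-18-oate (5α-H, trans-fused), via cis-fused enone 18 (not isolated)
Conditions: Dess–Martin periodinane, NaHCO3, CH2Cl2, 0 °C; aqueous work-up; then NaOMe (0.3 equiv), MeOH, rt
Reagents that add atoms: none
Why: Dess–Martin oxidation of the allylic alcohol gives the 7-en-6-one, and methoxide then equilibrates C5 (α′ to the ketone) through the cross-conjugated dienolate to the trans-fused decalin, which should be the more stable epimer as in the natural 6-oxo-7-ene terpenoids (thermodynamic epimerisation); this sets C5.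

Step 13
Reactants: 19 trans-fused enone
Product: 20 methyl 12-(benzyloxy)-7α,8α-epoxy-6-oxo-13,14,15,16-tetranorlabdan-18-oate
Conditions: 30 % H2O2, NaOH, MeOH, 0 °C → rt
Reagents that add atoms: hydrogen peroxide, OO
Why: Weitz–Scheffer nucleophilic epoxidation: hydroperoxide anion should add to C8 from the α-face, opposite the syn-axial C20 methyl, and the enolate closes the epoxide on the same face, which places the C8 oxygen α with the C17 methyl β.

Step 14
Reactants: 20 epoxy ketone
Product: 22 methyl 12-(benzyloxy)-6α,8α-dihydroxy-13,14,15,16-tetranorlabdan-18-oate, via 8α-hydroxy-6-ketone 21 (not isolated)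
Conditions: SmI2 (5–6 equiv), THF–MeOH, −78 °C; then H2O, −78 → 0 °C
Reagents that add atoms: none
Why: SmI2 first cleaves the C7–O bond of the α,β-epoxy ketone (ketyl to samarium enolate) with retention of the C8 oxygen, and further electron transfer reduces the C6 ketone under thermodynamic-type control to the equatorial 6α-alcohol, because the axial 6β position faces three syn-axial methyls (C17, C19, C20).

Step 15
Reactants: 22 diol
Product: 23 methyl 12-(benzyloxy)-6α,8α-bis(triethylsilyloxy)-13,14,15,16-tetranorlabdan-18-oate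
Conditions: Et3SiOTf, 2,6-lutidine, CH2Cl2, −78 → 0 °C
Reagents that add atoms: triethylsilyl trifluoromethanesulfonate, CC[Si](CC)(CC)OS(=O)(=O)C(F)(F)F
Why: Silyl triflate protection of both the secondary and the tertiary hydroxyl; masking the 8α-OH is needed because a free 8α-hydroxyl would cyclise onto an electrophilic C12 to a tetrahydrofuran in steps 17 and 22.

Step 16
Reactants: 23 bis-silyl ether
Product: 24 methyl 12-hydroxy-6α,8α-bis(triethylsilyloxy)-13,14,15,16-tetranorlabdan-18-oate
Conditions: H2 (1 atm), Pd/C, EtOAc, rt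
Reagents that add atoms: none
Why: Hydrogenolysis of the benzyl ether; no alkene is present at this stage and silyl ethers survive in a non-protic solvent.

Step 17
Reactants: 24 primary alcohol
Product: 25 methyl 12-iodo-6α,8α-bis(triethylsilyloxy)-13,14,15,16-tetranorlabdan-18-oate
Conditions: I2, PPh3, imidazole, CH2Cl2, 0 °C
Reagents that add atoms: iodine, II
Why: Appel-type iodination of the primary alcohol through the alkoxyphosphonium salt (SN2 by iodide).

**Butenolide fragment**

Step 18
Reactants: 26 pent-3-yn-1-ol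
Product: 28 (E)-4-iodopent-3-en-1-ol, via alkenylzirconocene 27 (not isolated)
Conditions: Cp2Zr(H)Cl (2.3 equiv), THF, rt → 45 °C; then I2, 0 °C
Reagents that add atoms: iodine, II
Why: Hydrozirconation (syn addition, zirconium at the less hindered methyl-bearing carbon after equilibration with excess reagent) followed by iodinolysis with retention should give the E vinyl iodide.

Step 19
Reactants: 28 (E)-4-iodopent-3-en-1-ol
Product: 29 (E)-4-iodopent-3-enal
Conditions: Dess–Martin periodinane, NaHCO3, CH2Cl2, 0 °C; used at once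
Reagents that add atoms: none
Why: Buffered Dess–Martin oxidation gives the β,γ-unsaturated aldehyde without base or acid that would move the double bond into conjugation.

Step 20
Reactants: 29 (E)-4-iodopent-3-enal; 30 methyl propiolate
Product: 31 methyl (4S,6E)-4-hydroxy-7-iodooct-6-en-2-ynoate
Conditions: (R,R)-ProPhenol (20 mol %), ZnMe2, Ph3P=O (20 mol %), toluene, 4 °C
Reagents that add atoms: none
Why: Zinc–ProPhenol-catalysed enantioselective alkynylation of an aldehyde: the dinuclear zinc complex binds aldehyde and zinc alkynide and delivers the alkyne to one carbonyl face, which sets the C16 carbinol centre under reagent control.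

Step 21
Reactants: 31 γ-hydroxy ynoate
Product: 33 (5S)-5-[(2E)-3-iodobut-2-en-1-yl]-4-methylfuran-2(5H)-one, via Z-hydroxy enoate 32 (not isolated)
Conditions: Me2CuLi (from CuI and MeLi, 3 equiv), THF, −78 °C; then aq. NH4Cl, rt
Reagents that add atoms: lithium dimethylcuprate, [Li+].C[Cu-]C
Why: Syn carbocupration of the ynoate places the new methyl trans to the ester, so the carbinol and the ester are cis and lactonise to the β-methyl butenolide; the vinyl iodide is inert to the cuprate at −78 °C and C16 is untouched.

**Fragment coupling and endgame**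

Step 22
Reactants: 25 primary iodide; 33 vinyl iodide butenolide
Product: 35 methyl 6α,8α-bis(triethylsilyloxy) (13E,16S)-seco-sesterterpenoid ester (the bis-silyl ether of 36), via alkylzinc iodide 34 (not isolated)
Conditions: Zn dust, LiCl, THF, 35 °C; then 33, Pd2(dba)3 (2.5 mol %), SPhos (10 mol %), THF–NMP, rt
Reagents that add atoms: none
Why: Negishi sp3–sp2 cross-coupling: zinc insertion into the primary iodide and palladium-catalysed coupling with the alkenyl iodide proceed with retention of the E geometry under neutral conditions that should leave the base-sensitive butenolide and its C16 centre intact.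

Step 23
Reactants: 35 coupled bis-silyl ether
Product: 36 methyl (1R,4aS,5R,6R,8S,8aR)-6,8-dihydroxy-1,4a,6-trimethyl-5-{(3E)-3-methyl-5-[(2S)-3-methyl-5-oxo-2,5-dihydrofuran-2-yl]pent-3-en-1-yl}decahydronaphthalene-1-carboxylate
Conditions: HF·pyridine, pyridine, THF, 0 °C → rt
Reagents that add atoms: none
Why: Buffered fluoride desilylation removes both silyl ethers without strong acid, which could otherwise add the 8α-OH across the C13=C14 bond.

Step 24
Reactants: 36 diol alkene
Product: 37 methyl (1R,4aS,5R,6R,8S,8aR)-5-{(4S)-4-hydroperoxy-3-methylidene-5-[(2S)-3-methyl-5-oxo-2,5-dihydrofuran-2-yl]pentyl}-6,8-dihydroxy-1,4a,6-trimethyldecahydronaphthalene-1-carboxylate (CNP0324515.1)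
Conditions: O2, tetraphenylporphyrin (cat.), visible light, CH2Cl2, −20 °C; preparative HPLC
Reagents that add atoms: dioxygen, O=O
Why: Schenck ene reaction: singlet oxygen adds to C14 of the electron-rich trisubstituted alkene with hydrogen abstraction from the methyl group cis to C15 (cis effect), which moves the double bond to the exocyclic position; C14 is not directed by the substrate, so the (14S)-hydroperoxide is expected alongside its C14 epimer and the tertiary C13 hydroperoxide and is isolated by HPLC, the electron-poor butenolide being inert.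

**Compound list**

1 | methyl 2-oxocyclohexane-1-carboxylate | COC(=O)C1CCCCC1=O | starting material
2 | L-valine tert-butyl ester | CC(C)[C@H](N)C(=O)OC(C)(C)C | starting material
3 | tert-butyl (S)-2-{[2-(methoxycarbonyl)cyclohex-1-en-1-yl]amino}-3-methylbutanoate | COC(=O)C1=C(N[C@@H](C(C)C)C(=O)OC(C)(C)C)CCCC1 | intermediate
4 | methyl (R)-1-methyl-2-{[(S)-1-(tert-butoxy)-3-methyl-1-oxobutan-2-yl]imino}cyclohexane-1-carboxylate | COC(=O)[C@]1(C)CCCCC1=N[C@@H](C(C)C)C(=O)OC(C)(C)C | intermediate
5 | methyl (R)-1-methyl-2-oxocyclohexane-1-carboxylate | COC(=O)[C@]1(C)CCCCC1=O | intermediate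
6 | methyl (1R)-1,3-dimethyl-2-oxocyclohexane-1-carboxylate (C3 epimers) | COC(=O)[C@]1(C)CCCC(C)C1=O | intermediate
7 | methyl (R)-1,3-dimethyl-2-{[(trifluoromethyl)sulfonyl]oxy}cyclohex-2-ene-1-carboxylate | COC(=O)[C@]1(C)CCCC(C)=C1OS(=O)(=O)C(F)(F)F | intermediate
8 | methyl (R)-1,3-dimethylcyclohex-2-ene-1-carboxylate | COC(=O)[C@]1(C)CCCC(C)=C1 | intermediate
9 | (R)-1,3-dimethylcyclohex-2-ene-1-carboxylic acid | OC(=O)[C@]1(C)CCCC(C)=C1 | intermediate
10 | 3-(benzyloxy)propanal | O=CCCOCc1ccccc1 | starting material
11 | 2-(triphenyl-λ5-phosphanylidene)propanal | CC(C=O)=P(c1ccccc1)(c1ccccc1)c1ccccc1 | starting material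
12 | (E)-5-(benzyloxy)-2-methylpent-2-enal | O=C/C(C)=C/CCOCc1ccccc1 | intermediate
13 | (E)-{[(4-methylhex-3-en-5-yn-1-yl)oxy]methyl}benzene | C#C/C(C)=C/CCOCc1ccccc1 | intermediate
14 | (1Z,3E)-6-(benzyloxy)-3-methylhexa-1,3-dien-1-yl (R)-1,3-dimethylcyclohex-2-ene-1-carboxylate | O=C(O/C=C\C(C)=C\CCOCc1ccccc1)[C@]1(C)CCCC(C)=C1 | intermediate
15 | 12-(benzyloxy)-13,14,15,16-tetranor-5β-labd-7-en-18,6α-olide | O=C1O[C@H]2C=C(C)[C@H](CCOCc4ccccc4)[C@@]3(C)CCC[C@]1(C)[C@@H]23 | intermediate
16 | potassium 12-(benzyloxy)-6α-hydroxy-13,14,15,16-tetranor-5β-labd-7-en-18-oate | O(Cc1ccccc1)CC[C@@H]1[C@@]2(C)CCC[C@@](C)(C(=O)[O-])[C@H]2[C@@H](O)C=C1C.[K+] | intermediate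
17 | methyl 12-(benzyloxy)-6α-hydroxy-13,14,15,16-tetranor-5β-labd-7-en-18-oate | O(Cc1ccccc1)CC[C@@H]1[C@@]2(C)CCC[C@@](C)(C(=O)OC)[C@H]2[C@@H](O)C=C1C | intermediate
18 | methyl 12-(benzyloxy)-6-oxo-13,14,15,16-tetranor-5β-labd-7-en-18-oate | O(Cc1ccccc1)CC[C@@H]1[C@@]2(C)CCC[C@@](C)(C(=O)OC)[C@H]2C(=O)C=C1C | intermediate
19 | methyl 12-(benzyloxy)-6-oxo-13,14,15,16-tetranorlabd-7-en-18-oate (5α-H) | O(Cc1ccccc1)CC[C@@H]1[C@@]2(C)CCC[C@@](C)(C(=O)OC)[C@@H]2C(=O)C=C1C | intermediate
20 | methyl 12-(benzyloxy)-7α,8α-epoxy-6-oxo-13,14,15,16-tetranorlabdan-18-oate | O(Cc1ccccc1)CC[C@@H]1[C@@]2(C)CCC[C@@](C)(C(=O)OC)[C@@H]2C(=O)[C@H]3O[C@@]13C | intermediate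
21 | methyl 12-(benzyloxy)-8α-hydroxy-6-oxo-13,14,15,16-tetranorlabdan-18-oate | O(Cc1ccccc1)CC[C@@H]1[C@@]2(C)CCC[C@@](C)(C(=O)OC)[C@@H]2C(=O)C[C@@]1(C)O | intermediate
22 | methyl 12-(benzyloxy)-6α,8α-dihydroxy-13,14,15,16-tetranorlabdan-18-oate | O(Cc1ccccc1)CC[C@@H]1[C@@]2(C)CCC[C@@](C)(C(=O)OC)[C@@H]2[C@@H](O)C[C@@]1(C)O | intermediate
23 | methyl 12-(benzyloxy)-6α,8α-bis(triethylsilyloxy)-13,14,15,16-tetranorlabdan-18-oate | O(Cc1ccccc1)CC[C@@H]1[C@@]2(C)CCC[C@@](C)(C(=O)OC)[C@@H]2[C@@H](O[Si](CC)(CC)CC)C[C@@]1(C)O[Si](CC)(CC)CC | intermediate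
24 | methyl 12-hydroxy-6α,8α-bis(triethylsilyloxy)-13,14,15,16-tetranorlabdan-18-oate | OCC[C@@H]1[C@@]2(C)CCC[C@@](C)(C(=O)OC)[C@@H]2[C@@H](O[Si](CC)(CC)CC)C[C@@]1(C)O[Si](CC)(CC)CC | intermediate
25 | methyl 12-iodo-6α,8α-bis(triethylsilyloxy)-13,14,15,16-tetranorlabdan-18-oate | ICC[C@@H]1[C@@]2(C)CCC[C@@](C)(C(=O)OC)[C@@H]2[C@@H](O[Si](CC)(CC)CC)C[C@@]1(C)O[Si](CC)(CC)CC | intermediate
26 | pent-3-yn-1-ol | CC#CCCO | starting material
27 | O,C4-bis(chlorozirconocene) derivative of (E)-pent-3-en-1-ol | C/C(=C\CCO[Zr](Cl)(C1C=CC=C1)C1C=CC=C1)[Zr](Cl)(C1C=CC=C1)C1C=CC=C1 | intermediate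
28 | (E)-4-iodopent-3-en-1-ol | I/C(C)=C/CCO | intermediate
29 | (E)-4-iodopent-3-enal | I/C(C)=C/CC=O | intermediate
30 | methyl propiolate | C#CC(=O)OC | starting material
31 | methyl (4S,6E)-4-hydroxy-7-iodooct-6-en-2-ynoate | COC(=O)C#C[C@@H](O)C/C=C(C)/I | intermediate
32 | methyl (2Z,4S,6E)-4-hydroxy-7-iodo-3-methylocta-2,6-dienoate | COC(=O)/C=C(C)\[C@@H](O)C/C=C(C)/I | intermediate
33 | (5S)-5-[(2E)-3-iodobut-2-en-1-yl]-4-methylfuran-2(5H)-one | I/C(C)=C/C[C@@H]1OC(=O)C=C1C | intermediate
34 | 12-(iodozincio) analogue of 25 | I[Zn]CC[C@@H]1[C@@]2(C)CCC[C@@](C)(C(=O)OC)[C@@H]2[C@@H](O[Si](CC)(CC)CC)C[C@@]1(C)O[Si](CC)(CC)CC | intermediate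
35 | 6α,8α-bis(triethylsilyl) ether of 36 | C/C(CC[C@@H]1[C@@]2(C)CCC[C@@](C)(C(=O)OC)[C@@H]2[C@@H](O[Si](CC)(CC)CC)C[C@@]1(C)O[Si](CC)(CC)CC)=C\C[C@@H]1OC(=O)C=C1C | intermediate
36 | methyl (1R,4aS,5R,6R,8S,8aR)-6,8-dihydroxy-1,4a,6-trimethyl-5-{(3E)-3-methyl-5-[(2S)-3-methyl-5-oxo-2,5-dihydrofuran-2-yl]pent-3-en-1-yl}decahydronaphthalene-1-carboxylate | C/C(CC[C@@H]1[C@@]2(C)CCC[C@@](C)(C(=O)OC)[C@@H]2[C@@H](O)C[C@@]1(C)O)=C\C[C@@H]1OC(=O)C=C1C | intermediate
37 | methyl (1R,4aS,5R,6R,8S,8aR)-5-{(4S)-4-hydroperoxy-3-methylidene-5-[(2S)-3-methyl-5-oxo-2,5-dihydrofuran-2-yl]pentyl}-6,8-dihydroxy-1,4a,6-trimethyldecahydronaphthalene-1-carboxylate | C=C(CC[C@@H]1[C@@]2(C)CCC[C@@](C)(C(=O)OC)[C@@H]2[C@@H](O)C[C@@]1(C)O)[C@H](C[C@@H]1OC(=O)C=C1C)OO | target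

**Step count**

Total: 24 steps. Longest linear sequence: 18 steps (1–6, 9–17, 22–24).

**Steps most likely to fail**

1. Step 10 (key cycloaddition). The unactivated, trisubstituted ring A alkene may not engage the diene before the dienyl ester decomposes (acyl migration, polymerisation), because the enol ester must also adopt its disfavoured lactone-like conformation. The fallback activates the dienophile; it sets out from 8 and comes back at 15. Allylic oxidation of 8 (Rh2(caprolactamate)4 cat., t-BuOOH, K2CO3, CH2Cl2) should give methyl (R)-1,3-dimethyl-4-oxocyclohex-2-ene-1-carboxylate F1. Saponification (KOH, then cold HCl) gives keto acid F2, which is kept cold because it is a vinylogous β-keto acid. Ruthenium-catalysed addition to 13 as in step 9 gives the enone-bearing dienyl ester F3. Its cyclisation (Me2AlCl, CH2Cl2, −20 °C → rt, or toluene, 120 °C) now uses a conjugated dienophile, with the tether still fixing regiochemistry and face, and should give the 1-oxo lactone F4. The extra C1 ketone is removed by NaBH4/CeCl3·7H2O reduction to carbinol F5, xanthate formation (NaH, CS2, MeI) to F6 and Barton–McCombie reduction (Bu3SnH, AIBN, toluene, 90 °C), which returns 15.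

2. Step 12 (C5 inversion). The base-mediated equilibration may stall at a cis/trans mixture or erode C9 through the extended dienolate. The fallback uses kinetic instead of thermodynamic control; it sets out from 17 and comes back at 19. Compound 17 is oxidised with Dess–Martin periodinane only and the cis-fused enone 18 is isolated. LiN(iPr)2 and Me3SiCl in THF at −78 °C should remove only the α′ proton H5 and give the cross-conjugated 6-(trimethylsilyloxy)-5,7-diene F7. Protonation at −78 °C (HCl in THF) should occur at C5 from the α-face, the β-face being screened by the C19 and C20 methyls, and give 19 directly.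

3. Step 24 (ene reaction). Oxygen transfer occurs without facial bias at C14 and competes with hydrogen abstraction from C15, so 37 may be a minor component that is hard to resolve from polar isomers. The fallback changes the stage and the form in which the isomers are separated; it sets out from 35 and comes back at 37. The bis-silyl ether 35 is photooxygenated under the same conditions to the protected hydroperoxide F8. The OOH group is capped with 2-methoxypropene/PPTS as the 2-methoxyprop-2-yl peroxyketal F9, a stable non-polar derivative on which the C14 epimers and the C13 regioisomer are separated on silica. HF·pyridine in THF, then AcOH–H2O–THF, removes silyl groups and ketal to give 37.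

**Further compounds**

F1 | step 10 | methyl (R)-1,3-dimethyl-4-oxocyclohex-2-ene-1-carboxylate | COC(=O)[C@]1(C)CCC(=O)C(C)=C1
F2 | step 10 | (R)-1,3-dimethyl-4-oxocyclohex-2-ene-1-carboxylic acid | OC(=O)[C@]1(C)CCC(=O)C(C)=C1
F3 | step 10 | (1Z,3E)-6-(benzyloxy)-3-methylhexa-1,3-dien-1-yl (R)-1,3-dimethyl-4-oxocyclohex-2-ene-1-carboxylate | O=C(O/C=C\C(C)=C\CCOCc1ccccc1)[C@]1(C)CCC(=O)C(C)=C1
F4 | step 10 | 1-oxo analogue of lactone 15 | O=C1O[C@H]2C=C(C)[C@H](CCOCc4ccccc4)[C@@]3(C)C(=O)CC[C@]1(C)[C@@H]23
F5 | step 10 | 1-hydroxy analogue of lactone 15 | O=C1O[C@H]2C=C(C)[C@H](CCOCc4ccccc4)[C@@]3(C)C(O)CC[C@]1(C)[C@@H]23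
F6 | step 10 | S-methyl xanthate of F5 | O=C1O[C@H]2C=C(C)[C@H](CCOCc4ccccc4)[C@@]3(C)C(OC(=S)SC)CC[C@]1(C)[C@@H]23
F7 | step 12 | methyl 12-(benzyloxy)-6-(trimethylsilyloxy)-13,14,15,16-tetranorlabda-5,7-dien-18-oate | O(Cc1ccccc1)CC[C@@H]1[C@@]2(C)CCC[C@@](C)(C(=O)OC)C2=C(O[Si](C)(C)C)C=C1C
F8 | step 24 | 6α,8α-bis(triethylsilyl) ether of 37 | C=C(CC[C@@H]1[C@@]2(C)CCC[C@@](C)(C(=O)OC)[C@@H]2[C@@H](O[Si](CC)(CC)CC)C[C@@]1(C)O[Si](CC)(CC)CC)[C@H](C[C@@H]1OC(=O)C=C1C)OO
F9 | step 24 | 2-methoxyprop-2-yl peroxyketal of F8 | C=C(CC[C@@H]1[C@@]2(C)CCC[C@@](C)(C(=O)OC)[C@@H]2[C@@H](O[Si](CC)(CC)CC)C[C@@]1(C)O[Si](CC)(CC)CC)[C@H](C[C@@H]1OC(=O)C=C1C)OOC(C)(C)OC
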